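**The reading.** At 8.0 min you look into Tuesday's flask and ask about rates: how fast target first came, and how that speed faded.

| flask | solid substrate | coupling partner | temperature | remark | time |
|---|---|---|---|---|---|
| Tuesday's | 34 mM | 34 mM | 25 °C | the very flask that is asked about, followed so far |  |
| Monday's | 34 mM | 34 mM | 10 °C | run made earlier |  |
| flask | 34 mM | 34.0 mM | 25 °C |  | 8.0 min |

| run | time / min | target / % | solid substrate / % |
|---|---|---|---|
| Tuesday's | 0.417 | 3.7 | 65.2 |
| Tuesday's | 1.33 | 11.5 | 57.1 |
| Tuesday's | 2.50 | 14.6 | 53.2 |
| Tuesday's | 4.00 | 14.8 | 52.2 |
| Tuesday's | 5.00 | 14.4 | 52.4 |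
| Tuesday's | 6.00 | 14.8 | 52.5 |
| Monday's | 0.833 | 4.1 | 64.7 |
| Monday's | 3.00 | 10.0 | 56.3 |
| Monday's | 5.00 | 16.1 | 52.1 |
| Monday's | 8.00 | 21.3 | 46.6 |
| Monday's | 10.0 | 23.6 | 44.7 |
| Monday's | 12.0 | 26.2 | 43.0 |

(standard deviation of a reading: 0.5 percentage points)

- dusk: at 8.0 min add coupling partner, 50.0 % of the amount charged, then wait 2.5 min
- dawn: change nothing and wait 2.5 min more
- autumn: at 8.0 min raise the temperature by 25 K, then wait 2.5 min

1. target, in percent of the solid substrate first charged, at 8.0 min
2. the remedy with the largest gain of target, or "none" below 2 percentage points (dusk / dawn / autumn / none)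
3. target present, in percent of the solid substrate first charged, after dawn
4. target present, in percent of the solid substrate first charged, after autumn

- the volume of additions can be left aside
- at the start none of the solid substrate is in solution
- a reading or a percentage of target counts all its forms, free or not

**Fading rate.** In Tuesday's run target starts at 0.0887 min⁻¹ as a fraction of the charge, and by 2.50 min the rate read between neighbouring points is 0.0265 min⁻¹, a fall by a factor 3.35; the last rate I can read, 0.001333 min⁻¹, lies within the scatter. The solid substrate reading still stands at 52.5 %; coupling partner is not read, and my assumption is that its amount falls with the rate. In Monday's run, at 10 °C, the start rate is 0.0492 min⁻¹, lower by a factor 1.80, and the rate read between neighbouring points is down by a factor 2.84 by 8.00 min and 4.28 by 10.0 min, so a like fall comes later by a factor between 3.20 and 4.00, which is more than the factor by which the start is slower.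

**Working time.** Divide Tuesday's plateau, 14.7 %, by the start rate and you get 1.65 min: the working time, the span for which the start rate, held steady, would make the plateau. My reckoning puts the flask at that plateau, and waiting adds 0.33 percentage points. Fresh partner at 50.0 % of the charge should restart the rate at that fraction for one working time, a gain of 7.3 points.

**The forecast.** It argues differently: “A plateau that is lower when warmer and reached about eight times faster suggests an exothermic reversible coupling”. It gives 14.7 % now, 14.7 % after dawn and 4 % after autumn, and it chooses dusk, with a gain of about 5 points where mine is 7.3 points.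

    solid substrate ⇌ dissolved substrate, rate k1*(cs1 - [dissolved substrate]) while solid is left; crystals form when [dissolved substrate] > cs1 (solubility = 11.0 mM, k = 0.185 s⁻¹)
    solid product ⇌ target, rate k2*(cs2 - [target]) while solid is left; crystals form when [target] > cs2 (solubility = 2.90 mM, k = 0.145 s⁻¹)
    coupling partner → side product (k = 0.0101 s⁻¹, Ea = 84.0 kJ mol⁻¹)
    dissolved substrate + coupling partner ⇌ target (K = 198 L mol⁻¹, k = 0.218 L mol⁻¹ s⁻¹, Ea = 52.0 kJ mol⁻¹, ΔH = −36.0 kJ mol⁻¹)
    (constants at 25 °C)

**The result.** The flask gives 14.3 %, 13.2 % after dawn and 1.72 % after autumn, and dusk gains 6.9 points, so fresh partner is the remedy. The limiting reagent, coupling partner, is down to 1.0 % at 8.00 min, and its half-life by the side step, 1.1 min, compares with 1.14 min from the working time. Now take the neighbour charged with 8.5 mM of solid substrate. Tuesday's flask held dissolved substrate at 31.6 % of its charge, so scaling the start rate down to the neighbour's charge, with the same working time, gives 46.3 %. The neighbour reads 32.4 % at 8.00 min, with solid substrate at 0 % and dissolved substrate at 67.6 %.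

Readings and results are calculated for substances that don't exist; noise was put on by code.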